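I began with the plateaus.

| setting | Sunday's | Friday's | flask |
|---|---|---|---|
| substrate | 0.050 M | 0.20 M | 0.10 M |
| partner | 0.50 M (in portions, 3) | 0.50 M (in portions, 3) | 0.500 M (in portions, 3) |
| remark | run made earlier; portions every 80 min | run made earlier; portions every 80 min | the portions of partner follow each other after 80 min, the first at the start |
| time |  |  | 3.0 d |

| run | time / h | isomer of the product / % | over-reaction product / % | target / % |
|---|---|---|---|---|
| Sunday's | 3.00 | 45 | 9 | 6 |
| Sunday's | 6.00 | 53 | 18 | 2 |
| Sunday's | 10.0 | 51 | 17 | 2 |
| Sunday's | 15.0 | 53 | 16 | 0 |
| Sunday's | 25.0 | 52 | 15 | 0 |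
| Sunday's | 40.0 | 53 | 15 | 0 |
| Friday's | 3.00 | 24 | 6 | 2 |
| Friday's | 6.00 | 31 | 7 | 2 |
| Friday's | 10.0 | 26 | 11 | 4 |
| Friday's | 15.0 | 32 | 8 | 0 |
| Friday's | 25.0 | 31 | 9 | 0 |
| Friday's | 40.0 | 26 | 5 | 0 |

(each reading ± 2 percentage points)

* amount of isomer of the product at 3.0 d, in percent of the substrate charged
* amount of over-reaction product at 3.0 d, in percent of the substrate charged
* amount of target if the flask were left three thousand times as long, in percent of the substrate charged

- the numbers in the tables scatter by 2 percentage points (one standard deviation)

In both earlier runs, the readings of isomer and over-reaction product did not climb from 15.0 h to 40.0 h, and the target reading stood at 0 % in Sunday's run and 0 % in Friday's. I therefore took 3.0 d to lie on the plateau and expected no target. Averaging the last three readings, I found these kept fractions of the charge (isomer plus over-reaction product):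

Sunday: 68.0 %
Friday: 37.0 %

The bench rule treats the missing fraction as a small correction that grows in proportion to the charge. Friday's substrate charge was 4.00 times Sunday's, with the partner charge the same, so the rule gave 128 % missing, more than the charge itself. Friday's reading was 63.0 %, so the correction had stopped being small.

I therefore compared the missing fraction with the kept fraction, a kind of selectivity factor:

Sunday: 0.471
Friday: 1.70

These readings differ by a factor of 3.61, against 4.00 for the substrate charges. With the partner recipe held, I took the loss ratio per unit of substrate charge, averaged over both runs, as my measure: 8.96 M⁻¹.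

For this flask, my reckoning ran:

loss ratio: 0.896
kept fraction: 52.7 %
isomer's share of the kept fraction: 78.4 %
isomer: 41.3 %
over-reaction product: 11.4 %

The forecast, resting on “a loss second order in substrate (dimerisation) competing with the partner reaction”, gave 40 % of isomer and 12 % of over-reaction product at 3.0 d, and 0 % of target in the flask left for the long time asked, by a different formula from mine.

    2 substrate → self-condensation product (k = 0.00110 M⁻¹ s⁻¹)
    target → over-reaction product (k = 1.60 × 10⁻⁴ s⁻¹)
    substrate + partner → isomer of the product (k = 4.50 × 10⁻⁴ M⁻¹ s⁻¹)
    substrate + partner → target (k = 1.40 × 10⁻⁴ M⁻¹ s⁻¹)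

The flask gave 41.8 % of isomer and 13.0 % of over-reaction product at 3.0 d, and 0 % of target when left for the long time asked, so its loss ratio was 0.823, or 8.23 M⁻¹ per unit of substrate charge against the 8.96 M⁻¹ I carried. The missing material stood in this flask as 45.2 % of self-condensation product, counted as the substrate it holds, two to each, and that path is the main reason for the shortfall of isomer: the same flask without it held 76.3 % of isomer against 41.8 %. For the neighbour charged with 0.060 M of substrate, the measure gives a kept fraction of 65.0 %, and that flask kept 66.4 %.

The runs were generated by integration on assumed constants; noise was put on by code.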